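**Assumption:** enantiopure (R)-(+)-α-ionone (natural grade, ≥98% ee) is taken as a purchasable starting material.

## Retrosynthetic overview
1. δ-Carotene 16 ⇒ Wittig at C11=C12: ε-C15 phosphonium salt 14 + ψ-C25 aldehyde 11 (apo-12'-lycopenal).
2. 11 ⇒ mono-Wittig at C11'=C12': ψ-C15 phosphonium salt 8 + symmetrical C10 dialdehyde 9.
3. 8 ⇒ vinylpseudoionol 7 ⇒ pseudoionone 5, whose C7'–C8' bond comes from a [3,3]-sigmatropic propargyl Claisen (Saucy–Marbet) rearrangement of dehydrolinalool 1 with 2-methoxypropene 2 (key step).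
4. 14 ⇒ vinyl-α-ionol 13 ⇒ (R)-α-ionone 12. No ring is formed in the route: the ε-ring and its single stereocentre (6R) are bought intact.

## Route

**Step 1**
Reactants: 1 dehydrolinalool (rac-3,7-dimethyloct-6-en-1-yn-3-ol); 2 2-methoxypropene
Product: 5 (3E,5E)-pseudoionone, via propargyl isopropenyl ether 3 (not isolated), via allenyl ketone 4 (not isolated)
Conditions: 2 (3 equiv), p-TsOH (0.1 mol%), ligroin, sealed vessel, 60 → 90 °C; then cat. NaOH, MeOH, 0 °C; fractional distillation to collect the (3E,5E) isomer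
Reagents that add atoms: none
Why: Acid-catalysed transetherification gives the propargyl isopropenyl ether, whose irreversible [3,3]-sigmatropic propargyl Claisen (Saucy–Marbet) shift forms the C7'–C8' bond as a β-allenyl ketone that base conjugates to the dienone; the carbinol centre of 1 is destroyed, so no stereocentre is carried.

**Step 2**
Reactants: 5 (3E,5E)-pseudoionone; 6 vinylmagnesium bromide
Product: 7 vinylpseudoionol, (4E,6E)-3,7,11-trimethyldodeca-1,4,6,10-tetraen-3-ol (racemic)
Conditions: 6 (1.2 equiv, 1 M in THF), THF, −20 → 0 °C; then H2O, 0 °C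
Reagents that add atoms: none
Why: Grignard 1,2-addition to the dienone carbonyl at low temperature gives the tertiary bis-allylic alcohol, whose racemic carbinol centre is erased in step 3.

**Step 3**
Reactants: 7 vinylpseudoionol
Product: 8 triphenyl[(2E,4E,6E)-3,7,11-trimethyldodeca-2,4,6,10-tetraen-1-yl]phosphonium bromide
Conditions: PPh3·HBr (1.0 equiv), MeOH, 0 °C → rt, dark, N2; crystallise
Reagents that add atoms: triphenylphosphine hydrobromide, [PH+](c1ccccc1)(c1ccccc1)c1ccccc1.[Br-]
Why: Acid ionises the tertiary allylic alcohol to a delocalised pentadienyl cation that PPh3 traps at the unhindered primary terminus (SN1/SN2′ allylic transposition), and the E-configured salt is purified by crystallisation, which also purges residual 6Z material.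

**Step 4**
Reactants: 8 ψ-C15 phosphonium bromide; 9 (2E,4E,6E)-2,7-dimethylocta-2,4,6-trienedial (C10 dialdehyde)
Product: 11 apo-12'-lycopenal, via C15 ψ-ylide 10 (not isolated)
Conditions: 9 (2.5 equiv, excess recovered), NaOMe (1.1 equiv), CH2Cl2/MeOH, −10 → 20 °C, salt and base added slowly to 9; then heptane, 80 °C; chromatography
Reagents that add atoms: none
Why: Wittig olefination of the semi-stabilised allylic ylide stops at mono-addition because 9 is in excess and is more electrophilic than the longer polyenal formed, and the sterically hindered Z isomer at the new C11'=C12' bond relaxes thermally to E.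

**Step 5**
Reactants: 12 (R)-α-ionone; 6 vinylmagnesium bromide
Product: 13 vinyl-α-ionol, (1E)-3-methyl-1-[(1R)-2,6,6-trimethylcyclohex-2-en-1-yl]penta-1,4-dien-3-ol (mixture of C3 epimers)
Conditions: 6 (1.2 equiv), THF, −30 → 0 °C; then H2O, 0 °C
Reagents that add atoms: none
Why: Grignard 1,2-addition outruns enolisation at low temperature, so the purchased C6 centre (R) is untouched, and the new carbinol centre is an irrelevant epimer mixture destroyed in step 6.

**Step 6**
Reactants: 13 vinyl-α-ionol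
Product: 14 triphenyl{(2E,4E)-3-methyl-5-[(1R)-2,6,6-trimethylcyclohex-2-en-1-yl]penta-2,4-dien-1-yl}phosphonium bromide
Conditions: PPh3·HBr (1.0 equiv), MeOH, 0 °C → rt, dark, N2; crystallise
Reagents that add atoms: triphenylphosphine hydrobromide, [PH+](c1ccccc1)(c1ccccc1)c1ccccc1.[Br-]
Why: The same SN1/SN2′ phosphonium formation applies, with PPh3 capturing the pentadienyl cation at C11 faster than loss of the adjacent C6–H at 0 °C, so the (6R) centre is retained.

**Step 7**
Reactants: 14 ε-C15 phosphonium bromide; 11 apo-12'-lycopenal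
Product: 16 (6R)-δ-carotene, via C15 ε-ylide 15 (not isolated)
Conditions: 14 (1.2 equiv), NaOMe (1.3 equiv), CH2Cl2/MeOH, 0 → 20 °C; then heptane, reflux, 2–4 h; crystallise from CH2Cl2/MeOH
Reagents that add atoms: none
Why: Wittig olefination closes the C11=C12 bond, NaOMe deprotonates only the P–CH2 group and not C6–H so the (6R) centre survives, and the hindered 11Z isomer equilibrates thermally to the all-E polyene, which crystallises.

## Compound list
1 | dehydrolinalool (rac-3,7-dimethyloct-6-en-1-yn-3-ol) | CC(C)=CCCC(C)(O)C#C | starting material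
2 | 2-methoxypropene (isopropenyl methyl ether) | COC(C)=C | starting material
3 | propargyl isopropenyl ether, 3,7-dimethyl-3-(prop-1-en-2-yloxy)oct-6-en-1-yne | CC(C)=CCCC(C)(OC(C)=C)C#C | intermediate
4 | allenyl ketone, 6,10-dimethylundeca-4,5,9-trien-2-one | CC(C)=CCCC(C)=C=CCC(C)=O | intermediate
5 | (3E,5E)-pseudoionone, (3E,5E)-6,10-dimethylundeca-3,5,9-trien-2-one | CC(C)=CCC/C(C)=C/C=C/C(C)=O | intermediate
6 | vinylmagnesium bromide | C=C[Mg]Br | starting material
7 | vinylpseudoionol, (4E,6E)-3,7,11-trimethyldodeca-1,4,6,10-tetraen-3-ol (racemic) | CC(C)=CCC/C(C)=C/C=C/C(C)(O)C=C | intermediate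
8 | triphenyl[(2E,4E,6E)-3,7,11-trimethyldodeca-2,4,6,10-tetraen-1-yl]phosphonium bromide | CC(C)=CCC/C(C)=C/C=C/C(C)=C/C[P+](c1ccccc1)(c1ccccc1)c1ccccc1.[Br-] | intermediate
9 | (2E,4E,6E)-2,7-dimethylocta-2,4,6-trienedial (C10 dialdehyde) | O=C/C(C)=C/C=C/C=C(C)/C=O | starting material
10 | C15 ψ-ylide, [(2E,4E,6E)-3,7,11-trimethyldodeca-2,4,6,10-tetraen-1-ylidene]triphenylphosphorane | CC(C)=CCC/C(C)=C/C=C/C(C)=C/C=P(c1ccccc1)(c1ccccc1)c1ccccc1 | intermediate
11 | apo-12'-lycopenal, (2E,4E,6E,8E,10E,12E,14E)-2,7,11,15,19-pentamethylicosa-2,4,6,8,10,12,14,18-octaenal | CC(C)=CCC/C(C)=C/C=C/C(C)=C/C=C/C(C)=C/C=C/C=C(C)/C=O | intermediate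
12 | (R)-α-ionone, (3E)-4-[(1R)-2,6,6-trimethylcyclohex-2-en-1-yl]but-3-en-2-one | CC(=O)/C=C/[C@H]1C(C)=CCCC1(C)C | starting material
13 | vinyl-α-ionol, (1E)-3-methyl-1-[(1R)-2,6,6-trimethylcyclohex-2-en-1-yl]penta-1,4-dien-3-ol (C3 epimers) | C=CC(C)(O)/C=C/[C@H]1C(C)=CCCC1(C)C | intermediate
14 | triphenyl{(2E,4E)-3-methyl-5-[(1R)-2,6,6-trimethylcyclohex-2-en-1-yl]penta-2,4-dien-1-yl}phosphonium bromide | C(/C=C(C)/C=C/[C@H]1C(C)=CCCC1(C)C)[P+](c1ccccc1)(c1ccccc1)c1ccccc1.[Br-] | intermediate
15 | C15 ε-ylide, {(2E,4E)-3-methyl-5-[(1R)-2,6,6-trimethylcyclohex-2-en-1-yl]penta-2,4-dien-1-ylidene}triphenylphosphorane | c1ccccc1P(c1ccccc1)(c1ccccc1)=C/C=C(C)/C=C/[C@H]1C(C)=CCCC1(C)C | intermediate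
16 | (6R)-δ-carotene, (6R)-ε,ψ-carotene | CC(C)=CCC/C(C)=C/C=C/C(C)=C/C=C/C(C)=C/C=C/C=C(C)/C=C/C=C(C)/C=C/[C@H]1C(C)=CCCC1(C)C | target

## Step count
Total steps: 7.
Longest linear sequence: 5 steps (steps 1, 2, 3, 4, 7); the ε-branch (steps 5, 6) joins at step 7.

## Steps most likely to fail, with fallbacks

**Step 1.** The risks are acid-induced Rupe or Meyer–Schuster chemistry of the tertiary propargylic alcohol and a poor 5E/5Z ratio. The fallback sets out from 1 and comes back to the route at 4. Alcohol 1 is acylated with diketene (cat. DMAP, toluene, 0–25 °C) to give dehydrolinalyl acetoacetate F1. Heating F1 neat at 170–180 °C with a trace of Al(OiPr)3 triggers a Carroll [3,3] shift of its enol to the allenyl β-keto acid F2. F2 loses CO2 in the same pot and delivers allenyl ketone 4, which is conjugated to 5 by the base stage of step 1. No Brønsted acid is present at any point.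

**Step 4.** The risks are over-reaction to the bis-adduct and loss of valuable salt 8 to statistics. The fallback sets out from 9 and comes back at 11. Dialdehyde 9 is treated with neopentyl glycol (0.5 equiv, cat. p-TsOH, toluene, rt) and the C10 mono-acetal F3 is separated from unreacted 9, which is recycled. Ylide 10, generated from 8 as in step 4, then meets a single formyl group and gives the C25 acetal F4. Dilute aqueous H2SO4 in THF at rt releases 11. The desymmetrisation is thus moved onto the cheap C10 unit.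

**Step 6.** The risk is that the cation next to the doubly allylic C6–H causes proton loss to a retro-triene or erosion of the (6R) centre. The fallback sets out from 13 and comes back at 16, bypassing steps 6 and 7. Alcohol 13 is treated with Ph2PCl and Et3N (THF, −20 °C) to give the allyl diphenylphosphinite F5. On warming to rt, F5 undergoes a [2,3]-sigmatropic rearrangement to the crystalline (2E,4E)-dienyl diphenylphosphine oxide F6. Deprotonation of F6 (KOtBu, THF, −30 °C) and Horner–Wittig olefination with aldehyde 11 gives 16 directly after the heptane isomerisation. No carbocation is formed anywhere near C6.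

## Further compounds
F1 | step 1 | dehydrolinalyl acetoacetate, 3,7-dimethyloct-6-en-1-yn-3-yl 3-oxobutanoate | CC(C)=CCCC(C)(OC(=O)CC(C)=O)C#C
F2 | step 1 | allenyl β-keto acid, 2-acetyl-5,9-dimethyldeca-3,4,8-trienoic acid | CC(=O)C(C(=O)O)C=C=C(C)CCC=C(C)C
F3 | step 4 | C10 mono-acetal, (2E,4E,6E)-7-(5,5-dimethyl-1,3-dioxan-2-yl)-2-methylocta-2,4,6-trienal | O=C/C(C)=C/C=C/C=C(C)/C1OCC(C)(C)CO1
F4 | step 4 | C25 acetal, 5,5-dimethyl-2-[(2E,4E,6E,8E,10E,12E,14E)-7,11,15,19-tetramethylicosa-2,4,6,8,10,12,14,18-octaen-2-yl]-1,3-dioxane | CC(C)=CCC/C(C)=C/C=C/C(C)=C/C=C/C(C)=C/C=C/C=C(C)/C1OCC(C)(C)CO1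
F5 | step 6 | allyl diphenylphosphinite, (1E)-3-methyl-1-[(1R)-2,6,6-trimethylcyclohex-2-en-1-yl]penta-1,4-dien-3-yl diphenylphosphinite | C=CC(C)(OP(c1ccccc1)c1ccccc1)/C=C/[C@H]1C(C)=CCCC1(C)C
F6 | step 6 | dienyl diphenylphosphine oxide, {(2E,4E)-3-methyl-5-[(1R)-2,6,6-trimethylcyclohex-2-en-1-yl]penta-2,4-dien-1-yl}diphenylphosphine oxide | O=P(C/C=C(C)/C=C/[C@H]1C(C)=CCCC1(C)C)(c1ccccc1)c1ccccc1
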